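**Retrosynthetic overview**
1. Target 19 ⇒ anomeric acetate 17 + silyl ketene acetal 18. The last bond is C3–CH2CO2Me, made by axial attack on a cyclic peroxycarbenium ion, which gives the 3,4-cis arrangement.
2. 1,2-Dioxane 16 ⇒ oxolane lactol 14 + H2O2. This is the key step: the C6–O(peroxide) bond is formed in a catalyst-controlled, stereoconvergent ring expansion that sets the quaternary centre C6.
3. 14 ⇒ tertiary alcohol 12 (ozonolysis of the vinyl group) ⇒ ethyl ketone 8 + Grignard reagent from bromide 10 (C5–C6 bond).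
4. 8 ⇒ two Cu-catalysed asymmetric conjugate additions starting from methyl crotonate (C10, then C8); 10 ⇒ Cu-catalysed SN2′ ethylation of (E)-1,4-dibromobut-2-ene (C4).
5. Ring order: a temporary oxolane (step 7) is expanded to the 1,2-dioxane (step 8), the only ring of the target.

Assumption: for each chiral ligand or catalyst (Josiphos, Taniaphos, IDPi) the antipode used is the one that gives the descriptor written; the sense of induction is reagent-controlled and would be fixed in a first experiment.

**Step 1**
Reactants: 1 methyl (E)-but-2-enoate; 2 butylmagnesium bromide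
Product: 3 methyl (3S)-3-methylheptanoate
Conditions: CuBr·SMe2 (2 mol %), Josiphos (2.4 mol %), t-BuOMe, −75 °C; aq. NH4Cl
Reagents that add atoms: none
Why: Cu(I)/ferrocenyl-diphosphine-catalysed asymmetric conjugate addition of a Grignard reagent to an (E)-enoate; the ligand decides which face of the β-carbon receives butyl and so sets C10 (S).

**Step 2**
Reactants: 3 methyl (3S)-3-methylheptanoate
Product: 4 (3S)-3-methylheptanal
Conditions: DIBAL-H (1.05 equiv), CH2Cl2, −78 °C; Rochelle salt
Reagents that add atoms: none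
Why: Partial ester reduction with DIBAL-H stops at the aldehyde because the tetrahedral aluminate is stable at −78 °C; the β-stereocentre cannot epimerise.

**Step 3**
Reactants: 4 (3S)-3-methylheptanal; 5 diethyl (2-oxobutyl)phosphonate
Product: 6 (4E,7S)-7-methylundec-4-en-3-one
Conditions: NaH, THF, 0 °C to rt
Reagents that add atoms: none
Why: Horner–Wadsworth–Emmons olefination with a β-ketophosphonate gives the (E)-enone selectively.

**Step 4**
Reactants: 6 (4E,7S)-7-methylundec-4-en-3-one; 7 ethylmagnesium bromide
Product: 8 (5S,7S)-5-ethyl-7-methylundecan-3-one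
Conditions: CuBr·SMe2 (5 mol %), Josiphos (6 mol %), t-BuOMe, −75 °C; aq. NH4Cl
Reagents that add atoms: none
Why: Cu-catalysed asymmetric conjugate addition of EtMgBr to an acyclic enone; ligand control sets C8 (S), and the remote C10 centre exerts little bias.

**Step 5**
Reactants: 9 (E)-1,4-dibromobut-2-ene; 7 ethylmagnesium bromide
Product: 10 (3R)-3-(bromomethyl)pent-1-ene
Conditions: CuBr·SMe2 (1 mol %), Taniaphos (1.2 mol %), CH2Cl2, −75 °C
Reagents that add atoms: none
Why: Cu-catalysed asymmetric allylic alkylation (SN2′) of the symmetrical dibromide; ligand-controlled γ-attack sets C4 and leaves an unreactive homoallylic primary bromide.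

**Step 6**
Reactants: 10 (3R)-3-(bromomethyl)pent-1-ene; 8 (5S,7S)-5-ethyl-7-methylundecan-3-one
Product: 12 (3S,7S,9S)-3,5,7-triethyl-9-methyltridec-1-en-5-ol (both C5 epimers), via Grignard reagent 11 (not isolated)
Conditions: Mg, THF, rt; then 8, LaCl3·2LiCl (0.3 equiv), THF, 0 °C; aq. NH4Cl
Reagents that add atoms: none
Why: Grignard formation and 1,2-addition to the ketone (La(III) suppresses enolisation); the carbinol carbon (C6 of the target) is deliberately formed as both epimers because step 8 is stereoconvergent, and the β-stereocentre of the Grignard reagent is untouched.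

**Step 7**
Reactants: 12 (3S,7S,9S)-3,5,7-triethyl-9-methyltridec-1-en-5-ol
Product: 14 (3S)-3,5-diethyl-5-[(2S,4S)-2-ethyl-4-methyloctyl]oxolan-2-ol (C2/C5 epimers), via hydroxy aldehyde 13 (not isolated)
Conditions: O3, CH2Cl2, −78 °C; then Me2S, −78 °C to rt
Reagents that add atoms: ozone, [O-][O+]=O
Why: Ozonolysis with reductive work-up cleaves the only alkene, and the hydroxy aldehyde closes to the five-membered lactol, which shields the α-stereocentre C4 from enolisation.

**Step 8**
Reactants: 14 (3S)-3,5-diethyl-5-[(2S,4S)-2-ethyl-4-methyloctyl]oxolan-2-ol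
Product: 16 (4S,6S)-4,6-diethyl-6-[(2S,4S)-2-ethyl-4-methyloctyl]-1,2-dioxan-3-ol (C3 anomers), via hydroperoxyoxolane 15 (not isolated)
Conditions: anhydrous H2O2 in Et2O (2 equiv), IDPi (confined chiral imidodiphosphorimidate Brønsted acid, 5 mol %), MgSO4, CHCl3, −20 °C
Reagents that add atoms: hydrogen peroxide, OO
Why: Proposed new method: acid-catalysed acetal exchange turns the lactol into the hydroperoxyoxolane, the confined chiral acid then heterolyses the tertiary C6–O bond of either C6 epimer to one tertiary-carbocation/chiral-anion ion pair (stereoconvergent), and the tethered terminal peroxy oxygen recloses to the six-membered ring inside the anion pocket, which has to tell the small ethyl group from the long β-branched arm and so sets C6 (S); the ring expansion is estimated to be a few kcal/mol downhill (a peroxide C–O bond and a chair ring replace the strained oxolane ether); the closest known reactions are acid-catalysed SN1 perhydrolysis of tertiary alcohols and oxetanes, formation of 1,2-dioxolan-3-ols from β-hydroxy ketones and H2O2, and IDPi-catalysed asymmetric hydroalkoxylation and ion-pair control of purely aliphatic carbocations.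

**Step 9**
Reactants: 16 (4S,6S)-4,6-diethyl-6-[(2S,4S)-2-ethyl-4-methyloctyl]-1,2-dioxan-3-ol
Product: 17 (4S,6S)-4,6-diethyl-6-[(2S,4S)-2-ethyl-4-methyloctyl]-1,2-dioxan-3-yl acetate (C3 anomers)
Conditions: Ac2O, pyridine, DMAP (cat.), CH2Cl2, 0 °C
Reagents that add atoms: acetic anhydride, CC(=O)OC(C)=O
Why: Acylation of the peroxy-hemiacetal hydroxyl gives an anomeric acetate, the standard leaving group for generating the peroxycarbenium ion.

**Step 10**
Reactants: 17 (4S,6S)-4,6-diethyl-6-[(2S,4S)-2-ethyl-4-methyloctyl]-1,2-dioxan-3-yl acetate; 18 tert-butyl[(1-methoxyethenyl)oxy]dimethylsilane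
Product: 19 methyl 2-[(3S,4S,6S)-4,6-diethyl-6-[(2S,4S)-2-ethyl-4-methyloctyl]-1,2-dioxan-3-yl]acetate
Conditions: TMSOTf (0.2 equiv), CH2Cl2, −78 °C
Reagents that add atoms: none
Why: Lewis-acid ionisation to the cyclic peroxycarbenium ion and Mukaiyama-type addition of the silyl ketene acetal; the half-chair is locked with 4-Et pseudo-equatorial and 6-Et equatorial (the other half-chair has these two syn-diaxial), and chair-like axial attack anti to axial H4, on the face away from the axial C6 side chain, puts CH2CO2Me axial and cis to 4-Et, which is C3 (S).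

**Compound list**
1 | methyl (E)-but-2-enoate | C/C=C/C(=O)OC | starting material
2 | butylmagnesium bromide | CCCC[Mg]Br | starting material
3 | methyl (3S)-3-methylheptanoate | CCCC[C@H](C)CC(=O)OC | intermediate
4 | (3S)-3-methylheptanal | CCCC[C@H](C)CC=O | intermediate
5 | diethyl (2-oxobutyl)phosphonate | CCC(=O)CP(=O)(OCC)OCC | starting material
6 | (4E,7S)-7-methylundec-4-en-3-one | CCCC[C@H](C)C/C=C/C(=O)CC | intermediate
7 | ethylmagnesium bromide | CC[Mg]Br | starting material
8 | (5S,7S)-5-ethyl-7-methylundecan-3-one | CCCC[C@H](C)C[C@H](CC)CC(=O)CC | intermediate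
9 | (E)-1,4-dibromobut-2-ene | BrC/C=C/CBr | starting material
10 | (3R)-3-(bromomethyl)pent-1-ene | BrC[C@H](CC)C=C | intermediate
11 | [(2R)-2-ethylbut-3-en-1-yl]magnesium bromide (not isolated) | Br[Mg]C[C@H](CC)C=C | intermediate
12 | (3S,7S,9S)-3,5,7-triethyl-9-methyltridec-1-en-5-ol (both C5 epimers) | CCCC[C@H](C)C[C@H](CC)CC(O)(CC)C[C@H](CC)C=C | intermediate
13 | (2S,6S,8S)-2,4,6-triethyl-4-hydroxy-8-methyldodecanal (C4 epimers, not isolated) | CCCC[C@H](C)C[C@H](CC)CC(O)(CC)C[C@H](CC)C=O | intermediate
14 | (3S)-3,5-diethyl-5-[(2S,4S)-2-ethyl-4-methyloctyl]oxolan-2-ol (C2/C5 epimers) | CCCC[C@H](C)C[C@H](CC)CC1(CC)C[C@H](CC)C(O)O1 | intermediate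
15 | (3S)-3,5-diethyl-5-[(2S,4S)-2-ethyl-4-methyloctyl]-2-hydroperoxyoxolane (not isolated) | CCCC[C@H](C)C[C@H](CC)CC1(CC)C[C@H](CC)C(OO)O1 | intermediate
16 | (4S,6S)-4,6-diethyl-6-[(2S,4S)-2-ethyl-4-methyloctyl]-1,2-dioxan-3-ol (C3 anomers) | CCCC[C@H](C)C[C@H](CC)C[C@@]1(CC)C[C@H](CC)C(O)OO1 | intermediate
17 | (4S,6S)-4,6-diethyl-6-[(2S,4S)-2-ethyl-4-methyloctyl]-1,2-dioxan-3-yl acetate (C3 anomers) | CCCC[C@H](C)C[C@H](CC)C[C@@]1(CC)C[C@H](CC)C(OC(C)=O)OO1 | intermediate
18 | tert-butyl[(1-methoxyethenyl)oxy]dimethylsilane | C=C(OC)O[Si](C)(C)C(C)(C)C | starting material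
19 | methyl 2-[(3S,4S,6S)-4,6-diethyl-6-[(2S,4S)-2-ethyl-4-methyloctyl]-1,2-dioxan-3-yl]acetate | CCCC[C@H](C)C[C@H](CC)C[C@@]1(CC)C[C@H](CC)[C@H](CC(=O)OC)OO1 | target

**Step count**
Total: 10 steps. Longest linear sequence: 9 steps (1–4, then 6–10); step 5 is the one-step side branch.

**Three steps most likely to fail**

Step 8 (the proposed new step). The chiral anion may fail to distinguish ethyl from the side-chain arm, giving C6 near 1:1. Other risks are re-ionisation of 16 (erosion of selectivity), acid-induced Criegee/Hock cleavage of the hydroperoxy acetal, E1 loss to alkenes, and epimerisation of C4 through the open aldehyde. The fallback uses only known chemistry; it sets out from 12 and comes back at 16. SN1 perhydrolysis of tertiary alcohol 12 with anhydrous ethereal H2O2 and catalytic H2SO4 gives the tertiary hydroperoxide F1 as both C6 epimers. Ozonolysis of its vinyl group in CH2Cl2 at −78 °C lets the internal OOH trap the carbonyl oxide, giving the 3-hydroperoxy-1,2-dioxane F2. One equivalent of Me2S reduces the exocyclic OOH to give 16 as a roughly 1:1 mixture of C6 epimers. These are acetylated to 17 and the (6S) epimer is separated by preparative HPLC, so about half the material is lost.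

Step 10. The Lewis acid may fragment the peroxide or cause elimination to the 3,4-ene, and the silyl ketene acetal may give a lower cis/trans ratio than predicted. The fallback sets out from 17 and comes back at 19. Allyltrimethylsilane with SnCl4 in CH2Cl2 at −78 °C, the most robust peroxycarbenium nucleophile and subject to the same axial-attack argument, gives the 3-allyl-1,2-dioxane F3. Ozonolysis (O3, then Me2S) gives the dioxanyl acetaldehyde F4. Pinnick oxidation (NaClO2, NaH2PO4, 2-methyl-2-butene) gives the dioxanyl acetic acid F5, and TMSCHN2 in MeOH/toluene gives 19.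

Step 4. The ethyl enone may give 1,2-addition or a lower diastereomer ratio than the better-studied thioester substrates. The fallback sets out from 4 and comes back at 8. Wittig olefination of 4 with S-ethyl 2-(triphenylphosphoranylidene)ethanethioate gives the (E)-thioenoate F6. Cu/Josiphos-catalysed conjugate addition of EtMgBr, the benchmark substrate class for this catalyst, gives the thioester F7. Fukuyama coupling with EtZnI and PdCl2(PPh3)2 converts F7 into ketone 8.

**Further compounds**
F1 | step 8 | (3S,7S,9S)-3,5,7-triethyl-5-hydroperoxy-9-methyltridec-1-ene (both C5 epimers) | CCCC[C@H](C)C[C@H](CC)CC(OO)(CC)C[C@H](CC)C=C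
F2 | step 8 | (4S)-4,6-diethyl-6-[(2S,4S)-2-ethyl-4-methyloctyl]-3-hydroperoxy-1,2-dioxane (C3/C6 epimers) | CCCC[C@H](C)C[C@H](CC)CC1(CC)C[C@H](CC)C(OO)OO1
F3 | step 10 | (3S,4S,6S)-4,6-diethyl-6-[(2S,4S)-2-ethyl-4-methyloctyl]-3-(prop-2-en-1-yl)-1,2-dioxane | CCCC[C@H](C)C[C@H](CC)C[C@@]1(CC)C[C@H](CC)[C@H](CC=C)OO1
F4 | step 10 | 2-[(3S,4S,6S)-4,6-diethyl-6-[(2S,4S)-2-ethyl-4-methyloctyl]-1,2-dioxan-3-yl]acetaldehyde | CCCC[C@H](C)C[C@H](CC)C[C@@]1(CC)C[C@H](CC)[C@H](CC=O)OO1
F5 | step 10 | 2-[(3S,4S,6S)-4,6-diethyl-6-[(2S,4S)-2-ethyl-4-methyloctyl]-1,2-dioxan-3-yl]acetic acid | CCCC[C@H](C)C[C@H](CC)C[C@@]1(CC)C[C@H](CC)[C@H](CC(=O)O)OO1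
F6 | step 4 | S-ethyl (2E,5S)-5-methylnon-2-enethioate | CCCC[C@H](C)C/C=C/C(=O)SCC
F7 | step 4 | S-ethyl (3S,5S)-3-ethyl-5-methylnonanethioate | CCCC[C@H](C)C[C@H](CC)CC(=O)SCC
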